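The depside is cut at its aryl ester into a benzyl-protected ring A acid and a ring B phenol, and the plan rests on making ring B from two acyclic pieces. A Danheiser benzannulation joins a vinylketene, released by photochemical Wolff rearrangement of an E-configured diazoketone that already carries the C5' propyl group and the C4' benzyl ester, to a silyl ynol ether. This one operation forms C2'–C3', C1'–C6' and C3'–C4', closes ring B, and exploits its contiguous C3'–OH, C4'–carboxyl, C5'–propyl array with the meta C1' oxygen: the C3' hydroxyl emerges free and the C1' oxygen silylated. The diazoketone is made by diazo transfer to a methyl ketone, which avoids diazomethane.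

Key step: step 6

Remark: ring B locants are C1' (depside oxygen), C2' (H), C3' (OH), C4' (CO2H), C5' (propyl), C6' (H); the target has no stereocentre, so the only stereochemical element to control is the E geometry of the enoate carried from 8 to 11.

Step 1
Reactants: 1 butyltriphenylphosphonium bromide; 2 acetyl chloride
Product: 5 3-(triphenylphosphoranylidene)hexan-2-one, via butylidenetriphenylphosphorane 3 (not isolated), via acylphosphonium chloride 4 (not isolated)
Conditions: 1 (2 equiv), n-BuLi (2 equiv), THF, 0 °C; 2 (1 equiv, slow addition), −78 °C to rt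
Reagents that add atoms: none
Why: C-acylation of a non-stabilised phosphorus ylide by an acid chloride followed by transylidation, in which the second equivalent of 3 deprotonates the acidic salt 4 to the stabilised ylide 5, while slow addition of 2 at low temperature keeps 5 from being acylated on oxygen.

Step 2
Reactants: 6 dibenzyl L-tartrate
Product: 7 benzyl glyoxylate
Conditions: H5IO6, Et2O, rt; dried over 4 Å molecular sieves and used fresh
Reagents that add atoms: none
Why: Periodate glycol cleavage (Malaprade reaction) cuts the C2–C3 bond of the 1,2-diol and should give two equivalents of the aldehyde under conditions that leave the benzyl esters alone.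

Step 3
Reactants: 5 3-(triphenylphosphoranylidene)hexan-2-one; 7 benzyl glyoxylate
Product: 8 benzyl (E)-3-acetylhex-2-enoate
Conditions: CH2Cl2, rt to 40 °C
Reagents that add atoms: none
Why: Wittig reaction of a stabilised acyl ylide with the very electrophilic glyoxylate, which as usual for stabilised ylides should place the two carbonyl groups trans (the E, mesaconate-type geometry needed later), and the neutral conditions avoid base-induced migration of the double bond.

Step 4
Reactants: 8 benzyl (E)-3-acetylhex-2-enoate
Product: 11 benzyl (E)-3-(2-diazoacetyl)hex-2-enoate, via lithium enolate 9 (not isolated), via trifluoroacetyl diketone 10 (not isolated)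
Conditions: LiN(SiMe3)2, THF, −78 °C; CF3CO2CH2CF3, −78 °C; aq. HCl work-up; then MsN3, Et3N, H2O, MeCN, rt
Reagents that add atoms: methanesulfonyl azide, CS(=O)(=O)N=[N+]=[N-]
Why: Detrifluoroacetylative diazo transfer, in which kinetic enolisation of the methyl ketone and Claisen-type trifluoroacetylation give the activated 1,3-diketone 10, to which mesyl azide transfers the diazo group with loss of the trifluoroacetyl group; this sequence suits α,β-unsaturated methyl ketones because it avoids the dipolar cycloaddition that diazomethane would undergo with the electron-poor alkene, and it leaves the E geometry untouched.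

Step 5
Reactants: 12 3-phenylisoxazole
Product: 15 (triisopropylsilyloxy)ethyne, via 5-lithio-3-phenylisoxazole 13 (not isolated), via lithium ethynolate 14 (not isolated)
Conditions: n-BuLi, THF, −78 °C to 0 °C; iPr3SiOTf, −78 °C to 0 °C
Reagents that add atoms: triisopropylsilyl trifluoromethanesulfonate, CC(C)[Si](C(C)C)(C(C)C)OS(=O)(=O)C(F)(F)F
Why: Deprotonation at C5 of the isoxazole is followed by the known cycloreversion of 5-lithioisoxazoles (N–O and C3–C4 cleavage) into benzonitrile and the ynolate 14, and the bulky, hard silyl triflate should then silylate the ynolate on oxygen to give an ynol ether that the triisopropylsilyl group protects against 1,3-silyl shift.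

Step 6
Reactants: 11 benzyl (E)-3-(2-diazoacetyl)hex-2-enoate; 15 (triisopropylsilyloxy)ethyne
Product: 20 benzyl 2-hydroxy-6-propyl-4-(triisopropylsilyloxy)benzoate, via vinylketene 16 (not isolated), via vinylcyclobutenone 17 (not isolated), via dienylketene 18 (not isolated), via cyclohexadienone 19 (not isolated)
Conditions: 15 (2 equiv), hν (medium-pressure Hg lamp, Pyrex), ClCH2CH2Cl, rt; then 80 °C
Reagents that add atoms: none
Why: Irradiation should expel N2 from 11, and the Wolff shift of the alkenyl group gives vinylketene 16, whose electrophilic ketene carbon is attacked by the unsubstituted, nucleophilic carbon of 15 in a regioselective (2+2) cycloaddition to 17. A 4π-electrocyclic opening of 17 gives dienylketene 18, which closes ring B by a disrotatory 6π-electrocyclization that forms C3'–C4' and leads to 19, and enolisation then gives phenol 20. The closest known reaction type is the Danheiser benzannulation of α,β-unsaturated α'-diazo ketones with siloxyalkynes, which gives resorcinol monosilyl ethers by the same cascade. No stereocentre is set, since the sp3 centres of 17 and 19 vanish on aromatisation. Two selectivities are needed: the alkyne regiochemistry, secured by the polarisation of the ynol ether (its oxygen-bearing carbon bonds to the ketene α-carbon, so the silyloxy group lands meta to the new hydroxyl), and reaction through the ketene instead of lactonisation onto the ester, secured by the E alkene, which holds the ester away from the ketene and on the outside of the closing triene.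

Step 7
Reactants: 20 benzyl 2-hydroxy-6-propyl-4-(triisopropylsilyloxy)benzoate
Product: 21 benzyl 2,4-dihydroxy-6-propylbenzoate
Conditions: Bu4NF, AcOH, THF, 0 °C
Reagents that add atoms: none
Why: Fluoride-mediated desilylation, driven by the strong Si–F bond, should cleave the aryl silyl ether, and buffering with acetic acid keeps the liberated phenoxide from attacking the benzyl ester.

Step 8
Reactants: 22 olivetol (5-pentylresorcinol)
Product: 24 2,4-dihydroxy-6-pentylbenzaldehyde, via aryl iminium chloride 23 (not isolated)
Conditions: POCl3, DMF, 0 °C to rt; then H2O, 50 °C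
Reagents that add atoms: N,N-dimethylformamide, CN(C)C=O; water, O
Why: Vilsmeier–Haack formylation, in which the chloroiminium ion attacks the ring position para to one hydroxyl and ortho to the other, favoured over the position between the two hydroxyls, and hydrolysis of iminium salt 23 gives the aldehyde.

Step 9
Reactants: 24 2,4-dihydroxy-6-pentylbenzaldehyde
Product: 25 2,4-bis(benzyloxy)-6-pentylbenzaldehyde
Conditions: BnBr, K2CO3, DMF, 60 °C
Reagents that add atoms: benzyl bromide, BrCc1ccccc1
Why: Williamson ether synthesis should alkylate both phenoxides, the hydrogen-bonded ortho one included at this temperature, and benzyl is chosen so that every protecting group falls in the final hydrogenolysis.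

Step 10
Reactants: 25 2,4-bis(benzyloxy)-6-pentylbenzaldehyde
Product: 26 2,4-bis(benzyloxy)-6-pentylbenzoic acid
Conditions: NaClO2, NaH2PO4, 2-methyl-2-butene, t-BuOH/H2O, rt
Reagents that add atoms: sodium chlorite, [Na+].[O-]Cl=O
Why: Pinnick oxidation, in which chlorous acid oxidises the hindered, electron-rich aldehyde to the acid without touching the benzyl ethers and 2-methyl-2-butene scavenges the hypochlorous acid that would chlorinate the ring.

Step 11
Reactants: 21 benzyl 2,4-dihydroxy-6-propylbenzoate; 26 2,4-bis(benzyloxy)-6-pentylbenzoic acid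
Product: 28 benzyl 4-{[2,4-bis(benzyloxy)-6-pentylbenzoyl]oxy}-2-hydroxy-6-propylbenzoate, via mixed anhydride 27 (not isolated)
Conditions: (CF3CO)2O, toluene, rt
Reagents that add atoms: none
Why: Esterification through a mixed trifluoroacetic anhydride, the classical depside coupling, in which the hindered acid is activated as 27 and should acylate the C1' hydroxyl of 21 (para to the ester), while the C3' hydroxyl stays free because it is hydrogen-bonded to and shielded by the neighbouring ester carbonyl.

Step 12
Reactants: 28 benzyl 4-{[2,4-bis(benzyloxy)-6-pentylbenzoyl]oxy}-2-hydroxy-6-propylbenzoate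
Product: 29 4-[(2,4-dihydroxy-6-pentylbenzoyl)oxy]-2-hydroxy-6-propylbenzoic acid
Conditions: H2 (1 atm), 10% Pd/C, EtOAc, rt
Reagents that add atoms: none
Why: Catalytic hydrogenolysis should cleave the two benzyl ethers and the benzyl ester in one operation, while the aryl ester of the depside, the free acid and the phenols are inert to H2 over Pd/C under neutral conditions.

Compound list

1 | butyltriphenylphosphonium bromide | CCCC[P+](c1ccccc1)(c1ccccc1)c1ccccc1.[Br-] | starting material
2 | acetyl chloride | CC(=O)Cl | starting material
3 | butylidenetriphenylphosphorane | CCCC=P(c1ccccc1)(c1ccccc1)c1ccccc1 | intermediate (not isolated)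
4 | (2-oxohexan-3-yl)triphenylphosphonium chloride (racemic) | CCCC(C(C)=O)[P+](c1ccccc1)(c1ccccc1)c1ccccc1.[Cl-] | intermediate (not isolated)
5 | 3-(triphenylphosphoranylidene)hexan-2-one | CCCC(C(C)=O)=P(c1ccccc1)(c1ccccc1)c1ccccc1 | intermediate
6 | dibenzyl L-tartrate, dibenzyl (2R,3R)-2,3-dihydroxybutanedioate | O=C(OCc1ccccc1)[C@H](O)[C@@H](O)C(=O)OCc1ccccc1 | starting material
7 | benzyl glyoxylate (benzyl 2-oxoacetate) | O=CC(=O)OCc1ccccc1 | intermediate
8 | benzyl (E)-3-acetylhex-2-enoate | CCC/C(C(C)=O)=C\C(=O)OCc1ccccc1 | intermediate
9 | lithium (3E)-5-(benzyloxy)-5-oxo-3-propylpenta-1,3-dien-2-olate (lithium enolate of 8) | CCC/C(C(=C)O[Li])=C\C(=O)OCc1ccccc1 | intermediate (not isolated)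
10 | benzyl (E)-3-(4,4,4-trifluoro-3-oxobutanoyl)hex-2-enoate | CCC/C(C(=O)CC(=O)C(F)(F)F)=C\C(=O)OCc1ccccc1 | intermediate (not isolated)
11 | benzyl (E)-3-(2-diazoacetyl)hex-2-enoate | CCC/C(C(=O)C=[N+]=[N-])=C\C(=O)OCc1ccccc1 | intermediate
12 | 3-phenylisoxazole | c1ccc(-c2ccon2)cc1 | starting material
13 | 5-lithio-3-phenylisoxazole | [Li]c1cc(-c2ccccc2)no1 | intermediate (not isolated)
14 | lithium ethynolate | [Li]OC#C | intermediate (not isolated)
15 | (triisopropylsilyloxy)ethyne | C#CO[Si](C(C)C)(C(C)C)C(C)C | intermediate
16 | benzyl (2E)-5-oxo-3-propylpenta-2,4-dienoate (vinylketene) | CCC/C(C=C=O)=C\C(=O)OCc1ccccc1 | intermediate (not isolated)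
17 | benzyl (E)-3-[2-oxo-4-(triisopropylsilyloxy)cyclobut-3-en-1-yl]hex-2-enoate (racemic) | CCC/C(=C\C(=O)OCc1ccccc1)C1C(=O)C=C1O[Si](C(C)C)(C(C)C)C(C)C | intermediate (not isolated)
18 | benzyl (2E,4E)-7-oxo-3-propyl-5-(triisopropylsilyloxy)hepta-2,4,6-trienoate (dienylketene) | O=C=C/C(O[Si](C(C)C)(C(C)C)C(C)C)=C\C(CCC)=C\C(=O)OCc1ccccc1 | intermediate (not isolated)
19 | benzyl 2-oxo-6-propyl-4-(triisopropylsilyloxy)cyclohexa-3,5-diene-1-carboxylate (racemic) | CCCC1=CC(O[Si](C(C)C)(C(C)C)C(C)C)=CC(=O)C1C(=O)OCc1ccccc1 | intermediate (not isolated)
20 | benzyl 2-hydroxy-6-propyl-4-(triisopropylsilyloxy)benzoate | CCCc1cc(O[Si](C(C)C)(C(C)C)C(C)C)cc(O)c1C(=O)OCc1ccccc1 | intermediate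
21 | benzyl 2,4-dihydroxy-6-propylbenzoate | CCCc1cc(O)cc(O)c1C(=O)OCc1ccccc1 | intermediate
22 | olivetol (5-pentylresorcinol) | CCCCCc1cc(O)cc(O)c1 | starting material
23 | [(2,4-dihydroxy-6-pentylphenyl)methylidene]dimethylammonium chloride | CCCCCc1cc(O)cc(O)c1C=[N+](C)C.[Cl-] | intermediate (not isolated)
24 | 2,4-dihydroxy-6-pentylbenzaldehyde | CCCCCc1cc(O)cc(O)c1C=O | intermediate
25 | 2,4-bis(benzyloxy)-6-pentylbenzaldehyde | CCCCCc1cc(OCc2ccccc2)cc(OCc2ccccc2)c1C=O | intermediate
26 | 2,4-bis(benzyloxy)-6-pentylbenzoic acid | CCCCCc1cc(OCc2ccccc2)cc(OCc2ccccc2)c1C(=O)O | intermediate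
27 | 2,4-bis(benzyloxy)-6-pentylbenzoic trifluoroacetic anhydride | CCCCCc1cc(OCc2ccccc2)cc(OCc2ccccc2)c1C(=O)OC(=O)C(F)(F)F | intermediate (not isolated)
28 | benzyl 4-{[2,4-bis(benzyloxy)-6-pentylbenzoyl]oxy}-2-hydroxy-6-propylbenzoate | CCCCCc1cc(OCc2ccccc2)cc(OCc2ccccc2)c1C(=O)Oc1cc(O)c(C(=O)OCc2ccccc2)c(CCC)c1 | intermediate
29 | 4-[(2,4-dihydroxy-6-pentylbenzoyl)oxy]-2-hydroxy-6-propylbenzoic acid | CCCCCc1cc(O)cc(O)c1C(=O)Oc1cc(O)c(C(=O)O)c(CCC)c1 | target

Total step count: 12.
Longest linear sequence: 7 steps (steps 1, 3, 4, 6, 7, 11, 12).

Steps most likely to fail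

1. Step 6. The capture of the short-lived, ester-bearing vinylketene by the terminal ynol ether may be outrun by ketene oligomerisation, by E-to-Z photoisomerisation of the enoate followed by lactonisation of the ketene onto the ester carbonyl, or by 1,3-silyl migration in the ynol ether. The fallback builds ring B by a condensation route and needs none of compounds 1–20. It therefore sets out from no numbered compound but from commercial (E)-hept-3-en-2-one and dibenzyl malonate, and it comes back to the route at 21. Michael addition of the malonate anion followed by Claisen cyclisation of the methyl ketone onto one benzyl ester (NaH, THF, rt then reflux) should give benzyl 2,4-dioxo-6-propylcyclohexane-1-carboxylate F1. Bromination and dehydrobromination (Br2, 1 equiv, DMF, 0 °C then 80 °C) should aromatise F1 to 21.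

2. Step 5. The base may add to the C=N bond or to the nitrile that is released instead of removing the C5 proton, or the fragmentation of the lithio species may be incomplete before silylation. The fallback sets out from acetylene in place of 12 and comes back to the route at the ynolate 14, and so at 15. Monolithium acetylide F2 (acetylene, n-BuLi, THF, −78 °C) would be oxidised on carbon by lithium tert-butyl peroxide F3 (t-BuOOH, LiN(SiMe3)2, THF, −78 °C, then slow warming). This is the known oxidation of lithium acetylides to ynolates, and the ynolate 14 is then silylated with iPr3SiOTf as in step 5.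

3. Step 4. Site selectivity of the deprotonation may be lost, with the allylic CH2 of the propyl group (vinylogous to the ester) competing with the acetyl CH3, or the amide base may add in conjugate fashion to the ene-dicarbonyl system. The fallback sets out from 8 and comes back at 11 without a strong base. Soft enolisation (Me3SiOTf, Et3N, CH2Cl2, 0 °C), which can only engage the ketone, should give benzyl (2E)-3-propyl-4-(trimethylsilyloxy)penta-2,4-dienoate F4. Bromination of the silyl enol ether (N-bromosuccinimide, THF, 0 °C) gives benzyl (E)-3-(2-bromoacetyl)hex-2-enoate F5. N-Alkylation of N,N'-ditosylhydrazine by F5 (DBU, THF, 0 °C) gives benzyl (E)-3-{2-[1,2-bis(4-methylbenzenesulfonyl)hydrazin-1-yl]acetyl}hex-2-enoate F6, which loses two sulfinate groups under the same conditions to give 11.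

Further compounds

F1 | step 6 | benzyl 2,4-dioxo-6-propylcyclohexane-1-carboxylate (racemic, keto–enol mixture; both stereocentres are lost on aromatisation) | CCCC1CC(=O)CC(=O)C1C(=O)OCc1ccccc1
F2 | step 5 | lithium acetylide | [Li]C#C
F3 | step 5 | lithium tert-butyl peroxide | CC(C)(C)OO[Li]
F4 | step 4 | benzyl (2E)-3-propyl-4-(trimethylsilyloxy)penta-2,4-dienoate | CCC/C(C(=C)O[Si](C)(C)C)=C\C(=O)OCc1ccccc1
F5 | step 4 | benzyl (E)-3-(2-bromoacetyl)hex-2-enoate | CCC/C(C(=O)CBr)=C\C(=O)OCc1ccccc1
F6 | step 4 | benzyl (E)-3-{2-[1,2-bis(4-methylbenzenesulfonyl)hydrazin-1-yl]acetyl}hex-2-enoate | CCC/C(C(=O)CN(NS(=O)(=O)c1ccc(C)cc1)S(=O)(=O)c1ccc(C)cc1)=C\C(=O)OCc1ccccc1
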